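## Structural features

The target joins two benzene rings through a benzylic ester. Ring A is a 2-hydroxy-4-methoxy-3,6-dimethylbenzoyl unit (C1 carboxyl, C2 OH, C3 Me, C4 OMe, C5 H, C6 Me). Ring B is a pentasubstituted benzene fused to ring C, a five-membered lactone-lactol (3-hydroxyphthalide: C1 carbonyl, O2, C3 bearing OH), with OH at C7, the CH2–O–acyl arm at C6, OMe at C5 and H at C4. The only stereocentre is C3 of ring C, which is R (ring oxygen > hydroxyl > C3a > H) and has no stereogenic neighbour. Because C3 is a cyclic acyl hemiacetal that can open to the achiral 2-formylbenzoic acid, it is the element most easily lost. The benzylic ester is also fragile: it sits between the free C7 phenol and the C5 methoxy group, so base can expel the carboxylate through an ortho-quinone methide, strong acid can ionise it, and hydrogenolysis would cleave it. The real difficulties are three: an ester between a doubly ortho-substituted, hydrogen-bonded benzoic acid and a crowded benzylic alcohol; three carbon substituents on ring B at three oxidation levels (C1 acid, C3 aldehyde, C6–CH2 alcohol); and the late, mild setting of C3. The key step exploits ring A: its carbons C1–C6, with oxygens at C2 and C4 and the methyl at C3, are the aldol-aromatised form of carbons C2–C7 of a 4-methyl-3,5,7-trioxooctanoate whose ester oxygen is the ring B benzylic oxygen. The ester can therefore come from a ketene and ring A from closure of its C1–C6 bond.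

## Logic of the disconnections

21 to 20. The free C3 hydroxyl is traced back to its acetate; the bond involved is the acyl C–O bond, not the C3–O bond. The reason is that the hemiacetal must be unveiled last, from a configurationally stable acylal. The gain is a storable, stereodefined precursor. The demand is a neutral deacylation that does not ionise the lactol.

20 to 19. The O–acyl bond is cut and the stereocentre is traced back to the racemic lactol. The lability of C3 is turned to advantage: a chiral catalyst acylates one enantiomer while the other racemises through the open form. The gain is that no stereochemistry has to be carried through the synthesis. The demand is that acyl transfer be enantioselective and slower than racemisation.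

19 to 18. Two acetal C–O bonds are cut (the C7 aryl O–CH2OMe ether and the C3–OMe pseudo-ester). The C7 phenol must be masked in every basic step to block quinone methide formation, and the lactol must be masked against ketene and base. The gain is one final deprotection. The demand is acid mild enough for the benzylic ester.

18 to 17. The O–CH3 bond at ring A C4 is cut, because ring construction necessarily delivers a free resorcinol. The demand is selectivity for the unchelated C4 hydroxyl over the chelated C2 hydroxyl.

17 to 4 and 13 (through 16, 15 and 14). The ring A C1–C6 bond and the ester O–C(acyl) bond are cut. This removes ring A and the hindered ester in one operation and leaves two fragments of similar size. The demand is that the alcohol capture the ketene faster than the ketene cyclises on itself, and that the correct aldol mode win.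

4 to 3 to 2 to 1. Three C–C bonds of the side chain are cut in turn: terminal acyl–CH2, acyl–CH(Me), and CH2–CH3. Each is an enolate alkylation or acylation of a dioxinone. The demand is γ-selectivity of the extended enolates.

13 to 12 to 11. The benzylic C–H of the alcohol is traced to an aldehyde and the aryl O–CH2OMe bond is cut. The aldehyde is how the C6 carbon arrives; the demand is hydride selectivity for the aldehyde over the pseudo-ester.

11 to 10 to 8 (through 9). The C3–OMe bond is cut, and the C–O bonds at both benzylic carbons are traced to C–Br bonds. Both carbons are carried at the same (aldehyde) level, and only the one next to the carboxyl closes to the lactol. This replaces a rate-controlled differentiation of two methyl groups by a structural one.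

8 to 7 to 6 to 5. The C–Br bonds are traced to C–H, the aryl acetate to the phenol, and the C4 methyl ether to the phenol of a commodity arene. The demand is exhaustive benzylic bromination without ring bromination.

## Other disconnections considered

Alternative 1: The cut runs through ring B at C3a–C4 and C7–C7a. Ring B would be assembled from the oxygenated diene A1 (supplying C4–C7 with the methoxy group, the silyloxymethyl arm and the latent phenol) and the acetylenic ester A2 (supplying C3a and C7a with the acetal and the ester). The forward step is a polarity-matched (4+2) cycloaddition, in which the CH2 terminus of A1 bonds to the alkyne carbon bearing the acetal. Loss of methanol and of the trimethylsilyl group then gives arene A3.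
- In its favour: all five substituents arrive at the correct oxidation levels, and the C7 hydroxyl is already differentiated from the C5 methyl ether. No benzylic oxidation or reduction is needed. On redox economy this is better than the chosen plan, which spends four brominations and one reduction.
- Against it here: A1 is a fully substituted, hydrolytically sensitive ketene acetal that needs its own multistep preparation. The alkyne A2 is only moderately electron-poor, so heating would be required at temperatures where such dienes tend to decompose.
- Comparison: A3 is the open-chain equivalent of the 10-to-13 series and would need acetal exchange to the pseudo-ester, phenol protection and desilylation to reach 13. The step count to 13 is therefore about equal. Mechanistically it offers pericyclic regiocontrol instead of substituent-by-substituent manipulation. It leaves ring A and the hindered ester unsolved, so it is complementary to step 11 and not a replacement.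

Alternative 2: Three ring B bonds are cut (C7a–C3a, C6–C7, C4–C5), leading back to the tethered triyne A4. The forward step is a (2+2+2) cyclotrimerisation with RhCl(PPh3)3 that closes ring B, ring C and a temporary oxasilole to give tricycle A5. Oxidation of the aryl–silicon bond would then release diol A6.
- In its favour: three C–C bonds and three rings form in one step with regiochemistry fixed by the tethers, and the silicon tether turns into exactly the C7 hydroxyl and the C6 hydroxymethyl group. In bond-forming economy and convergence it is better than the chosen plan.
- Against it here: A4 combines a methoxy-alkyne, an alkynylsilyl ether and a propargylic acyloxy acetal, each labile, so its assembly would be long and delicate. Ester tethers cyclise reluctantly. The basic peroxide or fluoride needed to oxidise the aryl–silicon bond endangers the pseudo-ester.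
- Comparison: A6 has the same ring B pattern as 13 but lacks the phenol protection, so selective protection would still follow. The key step is shorter, the total route probably longer and riskier. Ring A and the ester are again not addressed.

Alternative 3: The cut is the oxygen insertion into the C1–C3 bond of ring C, leading back to the benzocyclobutenone A7, which already carries ring A. The forward step is a Baeyer–Villiger oxidation with m-CPBA and NaHCO3. The oxygen-substituted sp3 carbon is expected to migrate in preference to the aryl carbon, with retention, giving the bis-silyl ether A8; Si–O cleavage then gives 21.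
- In its favour: C3 configuration is transmitted by a stereospecific migration and not established by resolution at the end. The α-silyloxy ketone should be configurationally robust, because its enolisation would create an antiaromatic four-membered enol. On stereochemical logic this is better than the chosen plan. The final unmasking at oxygen without touching the C3–O bond is the equal of step 15.
- Against it here: enantioenriched A7 requires a pentasubstituted benzocyclobutenone with an asymmetric α-oxygenation, and no short access is evident. The peracid meets an electron-rich arene and a benzylic ester. Final removal of the phenolic silyl group next to the benzylic ester invites quinone methide formation unless buffered.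
- Comparison: it builds only ring C and presupposes rings A and B and the hindered ester. It is likely the longest of the four plans.

Key step: step 11

Remarks on the chemistry (assumptions and design changes):
- The target is taken as the (3R)-lactol. A 3-hydroxyphthalide can equilibrate with the open 2-formylbenzoic acid, so it is assumed to hold its configuration only in neutral, aprotic, cold media. C3 is therefore set in the last two steps.
- The sense of the lipase in step 14 is predicted from the empirical size model for secondary alcohols and would have to be confirmed; an enzyme of opposite preference is the direct substitute.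
- The atom mapping of the key step was checked and is consistent: chain C2–C7 of the triketo ester becomes ring A C1–C6, and the chain C4 methyl becomes the ring A C3 methyl.
- Design change 1: the base stage of the key step is run in THF and not in an alcohol, because alkoxide would isomerise the methyl pseudo-ester of ring C to the open methyl 2-formylbenzoate.
- Design change 2: a single benzylic bromination cannot reliably stop the two methyl groups of ring B at different levels (the methyl between the two oxygens is the more reactive, yet needs the lower level). Both are therefore taken to the aldehyde level, lactol formation differentiates them, and the remaining aldehyde is reduced.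

## Route

Step 1
Reactants: 1 2,2,6-trimethyl-4H-1,3-dioxin-4-one
Product: 2 6-ethyl-2,2-dimethyl-4H-1,3-dioxin-4-one
Conditions: LiN(i-Pr)2, THF, −78 °C; MeI, DMPU, −78 → −40 °C
Reagents that add atoms: iodomethane, CI
Why: Deprotonation of the C6 methyl gives the cross-conjugated lithium dienolate, which should be alkylated at the γ-carbon by MeI in the presence of DMPU (vinylogous enolate γ-alkylation); low temperature suppresses fragmentation of the dienolate.

Step 2
Reactants: 2 6-ethyl-2,2-dimethyl-4H-1,3-dioxin-4-one
Product: 3 2,2-dimethyl-6-(3-oxobutan-2-yl)-4H-1,3-dioxin-4-one (racemic)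
Conditions: LiN(SiMe3)2 (2.1 equiv), THF, −78 °C; AcCl (1 equiv), −78 → −40 °C; aq. NH4Cl
Reagents that add atoms: acetyl chloride, CC(=O)Cl
Why: The extended enolate of 2 is C-acylated at the γ-carbon (vinylogous Claisen-type acylation); the second equivalent of enolate deprotonates the more acidic product as it forms, which prevents double acylation.

Step 3
Reactants: 3 2,2-dimethyl-6-(3-oxobutan-2-yl)-4H-1,3-dioxin-4-one
Product: 4 6-(3,5-dioxohexan-2-yl)-2,2-dimethyl-4H-1,3-dioxin-4-one (racemic, enol tautomers)
Conditions: LiN(i-Pr)2 (2.5 equiv), THF, −78 °C; MeC(O)N(OMe)Me, −78 → −20 °C; AcOH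
Reagents that add atoms: N-methoxy-N-methylacetamide, CC(=O)N(C)OC
Why: Two equivalents of base give the dianion, and its more basic terminal methyl-ketone carbon attacks the N-methoxy-N-methyl amide (dianion Claisen condensation); the chelated tetrahedral adduct prevents over-addition and collapses to the 1,3-diketone on acidic quench.

Step 4
Reactants: 5 methyl 2,4-dihydroxy-3,6-dimethylbenzoate
Product: 6 methyl 2-hydroxy-4-methoxy-3,6-dimethylbenzoate
Conditions: MeI (1.1 equiv), K2CO3, acetone, 40 °C
Reagents that add atoms: iodomethane, CI
Why: The C4 hydroxyl is free while the C2 hydroxyl is locked in a six-membered hydrogen bond to the ester carbonyl, so phenoxide methylation (Williamson ether synthesis) should stop at the C4 mono-ether.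

Step 5
Reactants: 6 methyl 2-hydroxy-4-methoxy-3,6-dimethylbenzoate
Product: 7 methyl 2-(acetyloxy)-4-methoxy-3,6-dimethylbenzoate
Conditions: Ac2O, Et3N, DMAP (cat.), CH2Cl2, rt
Reagents that add atoms: acetic anhydride, CC(=O)OC(C)=O
Why: DMAP-catalysed acylation converts the chelated phenol into an aryl acetate, which is inert to bromine radicals and lowers the electron density of the ring so that nuclear bromination is disfavoured in step 6.

Step 6
Reactants: 7 methyl 2-(acetyloxy)-4-methoxy-3,6-dimethylbenzoate
Product: 8 methyl 2-(acetyloxy)-3,6-bis(dibromomethyl)-4-methoxybenzoate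
Conditions: NBS (4.6 equiv), AIBN (cat.), PhCF3, reflux, hν
Reagents that add atoms: N-bromosuccinimide, O=C1CCC(=O)N1Br
Why: Radical chain bromination (Wohl–Ziegler) with excess NBS should take both benzylic methyl groups to the gem-dibromide, a defined end point because a third bromination at each carbon is very slow; any cyclisation of the C6 dibromide onto the ester leads to the same product after step 7.

Step 7
Reactants: 8 methyl 2-(acetyloxy)-3,6-bis(dibromomethyl)-4-methoxybenzoate
Product: 10 6-formyl-3,7-dihydroxy-5-methoxy-2-benzofuran-1(3H)-one (racemic), via dialdehyde ester 9 (not isolated)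
Conditions: AgNO3, acetone/H2O, rt → 50 °C; then LiOH, THF/H2O, 0 °C; then 1 M HCl to pH 2
Reagents that add atoms: water, O; lithium hydroxide, [Li+].[OH-]
Why: Silver-assisted solvolysis converts both gem-dibromides into aldehydes; hydroxide then cleaves the aryl acetate and, assisted by the neighbouring formyl group, the methyl ester. Acidification closes the 2-formylbenzoic acid to the lactol, while the other aldehyde has no ortho carboxyl and stays free.

Step 8
Reactants: 10 6-formyl-3,7-dihydroxy-5-methoxy-2-benzofuran-1(3H)-one
Product: 11 6-formyl-7-hydroxy-3,5-dimethoxy-2-benzofuran-1(3H)-one (racemic)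
Conditions: MeOH, CSA (cat.), 50 °C; aqueous work-up at pH 3
Reagents that add atoms: methanol, CO
Why: Acid-catalysed pseudo-esterification of the 3-hydroxyphthalide gives the cyclic methyl acetal, which masks the lactol; any dimethyl acetal of the chelated, doubly ortho-substituted aldehyde should revert on aqueous work-up.

Step 9
Reactants: 11 6-formyl-7-hydroxy-3,5-dimethoxy-2-benzofuran-1(3H)-one
Product: 12 6-formyl-3,5-dimethoxy-7-(methoxymethoxy)-2-benzofuran-1(3H)-one (racemic)
Conditions: MOMCl, i-Pr2NEt, CH2Cl2, 0 °C → rt
Reagents that add atoms: chloromethyl methyl ether, COCCl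
Why: O-alkylation of the acidic phenol; no other hydroxyl is present, so there is no selectivity issue. The MOM ether blocks the phenol that would otherwise trigger quinone methide loss of the benzylic ester under base.

Step 10
Reactants: 12 6-formyl-3,5-dimethoxy-7-(methoxymethoxy)-2-benzofuran-1(3H)-one
Product: 13 6-(hydroxymethyl)-3,5-dimethoxy-7-(methoxymethoxy)-2-benzofuran-1(3H)-one (racemic)
Conditions: LiAlH(Ot-Bu)3, THF, −40 → 0 °C; aq. KNaC4H4O6
Reagents that add atoms: none
Why: The bulky, mild hydride should reduce the aldehyde much faster than the lactone, and the aprotic medium keeps the pseudo-ester closed so that the masked C3 aldehyde is not exposed to reduction.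

Step 11
Reactants: 4 6-(3,5-dioxohexan-2-yl)-2,2-dimethyl-4H-1,3-dioxin-4-one; 13 6-(hydroxymethyl)-3,5-dimethoxy-7-(methoxymethoxy)-2-benzofuran-1(3H)-one
Product: 17 [3,5-dimethoxy-7-(methoxymethoxy)-1-oxo-1,3-dihydro-2-benzofuran-6-yl]methyl 2,4-dihydroxy-3,6-dimethylbenzoate (racemic at C3 of ring C), via acylketene 14 (not isolated), via triketo ester 15 (not isolated), via aldol adduct 16 (not isolated)
Conditions: PhMe, 110 °C (4 added slowly to 13); then Cs2CO3, THF, 0 °C → rt; then AcOH, 40 °C
Reagents that add atoms: none
Why: At 110 °C 4 loses acetone by a retro-hetero-Diels–Alder reaction to give acylketene 14, and the primary benzylic hydroxyl of 13 adds to the ketene carbon to give β-keto ester 15, so the ester C–O bond forms without any acylation by the hindered ring A acid. Cs2CO3 then forms the enolate at C2, the most acidic carbon because it lies between the ester and a ketone, and this enolate adds to the C7 methyl ketone in a 6-(enolendo)-exo-trig aldol that closes ring A through its C1–C6 bond (16). Loss of water and enolisation of the two remaining ketones, completed by AcOH, aromatise the ring, and the chain C4 methyl ends between the two ring oxygens. The closest known reaction type is dioxinone thermolysis, alcohol capture of the acylketene and biomimetic aldol aromatisation of the triketo ester to a resorcylate ester. No stereocentre is created: those of 15 and 16 vanish on aromatisation and the racemic acetal carbon of 13 is a spectator. Capture by the alcohol must beat intramolecular O-capture of the ketene by the enolised diketone (pyranone formation), which is secured by generating 14 slowly in the presence of the unhindered primary alcohol. The C2-to-C7 aldol must beat the C8-to-C3 aldol and Claisen attack on the ester, which the higher acidity of C2 and a mild carbonate base should secure. The aprotic medium keeps the methyl pseudo-ester closed, and the MOM ether prevents quinone methide loss of the new benzylic ester.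

Step 12
Reactants: 17 [3,5-dimethoxy-7-(methoxymethoxy)-1-oxo-1,3-dihydro-2-benzofuran-6-yl]methyl 2,4-dihydroxy-3,6-dimethylbenzoate
Product: 18 [3,5-dimethoxy-7-(methoxymethoxy)-1-oxo-1,3-dihydro-2-benzofuran-6-yl]methyl 2-hydroxy-4-methoxy-3,6-dimethylbenzoate (racemic)
Conditions: MeI (1.2 equiv), K2CO3, acetone, rt
Reagents that add atoms: iodomethane, CI
Why: The ring A C4 hydroxyl, para to the ester and not hydrogen bonded, is alkylated (Williamson ether synthesis) while the chelated C2 hydroxyl is expected to stay free; ring B has no free hydroxyl at this stage.

Step 13
Reactants: 18 [3,5-dimethoxy-7-(methoxymethoxy)-1-oxo-1,3-dihydro-2-benzofuran-6-yl]methyl 2-hydroxy-4-methoxy-3,6-dimethylbenzoate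
Product: 19 (3,7-dihydroxy-5-methoxy-1-oxo-1,3-dihydro-2-benzofuran-6-yl)methyl 2-hydroxy-4-methoxy-3,6-dimethylbenzoate (racemic)
Conditions: 1 M HCl (aq)/THF 1:3, 40 °C
Reagents that add atoms: water, O
Why: Dilute aqueous acid cleaves the MOM ether and hydrolyses the pseudo-ester methyl acetal to the lactol (acetal hydrolysis); the benzylic ester should survive because ring B is an electron-poor push-pull arene that does not readily form a benzylic cation, and the hindered ring A ester resists acid hydrolysis.

Step 14
Reactants: 19 (3,7-dihydroxy-5-methoxy-1-oxo-1,3-dihydro-2-benzofuran-6-yl)methyl 2-hydroxy-4-methoxy-3,6-dimethylbenzoate (racemic)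
Product: 20 [(3R)-3-(acetyloxy)-7-hydroxy-5-methoxy-1-oxo-1,3-dihydro-2-benzofuran-6-yl]methyl 2-hydroxy-4-methoxy-3,6-dimethylbenzoate
Conditions: immobilised Burkholderia cepacia lipase, vinyl acetate, PhMe, 40 °C
Reagents that add atoms: vinyl acetate, CC(=O)OC=C
Why: Lipase-catalysed transesterification with an enol ester acylates one lactol enantiomer while the other racemises in situ by ring-chain tautomerism through the achiral 2-formylbenzoic acid (dynamic kinetic resolution). C3 is controlled by the enzyme's binding pocket: on the size model (aryl arm large, ring-oxygen arm medium) the (3R)-lactol is expected to react faster. The chelated phenols are not expected to be acylated by the enzyme.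

Step 15
Reactants: 20 [(3R)-3-(acetyloxy)-7-hydroxy-5-methoxy-1-oxo-1,3-dihydro-2-benzofuran-6-yl]methyl 2-hydroxy-4-methoxy-3,6-dimethylbenzoate
Product: 21 [(3R)-3,7-dihydroxy-5-methoxy-1-oxo-1,3-dihydro-2-benzofuran-6-yl]methyl 2-hydroxy-4-methoxy-3,6-dimethylbenzoate
Conditions: immobilised Burkholderia cepacia lipase, n-BuOH, t-BuOMe, 5 °C
Reagents that add atoms: none
Why: The lipase transfers the acetyl group to 1-butanol by acyl-oxygen cleavage (enzymatic alcoholysis of an acyl hemiacetal), so the C3–O bond and its configuration are untouched. The enzyme's preference for the (3R)-acetate matches that of step 14, and the neutral, anhydrous, cold medium avoids ionising the lactol.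

## Compound list

1 | 2,2,6-trimethyl-4H-1,3-dioxin-4-one | CC1=CC(=O)OC(C)(C)O1 | starting material
2 | 6-ethyl-2,2-dimethyl-4H-1,3-dioxin-4-one | CCC1=CC(=O)OC(C)(C)O1 | intermediate
3 | 2,2-dimethyl-6-(3-oxobutan-2-yl)-4H-1,3-dioxin-4-one (racemic) | CC(=O)C(C)C1=CC(=O)OC(C)(C)O1 | intermediate
4 | 6-(3,5-dioxohexan-2-yl)-2,2-dimethyl-4H-1,3-dioxin-4-one (racemic, enol tautomers) | CC(=O)CC(=O)C(C)C1=CC(=O)OC(C)(C)O1 | intermediate
5 | methyl 2,4-dihydroxy-3,6-dimethylbenzoate | COC(=O)c1c(C)cc(O)c(C)c1O | starting material
6 | methyl 2-hydroxy-4-methoxy-3,6-dimethylbenzoate | COC(=O)c1c(C)cc(OC)c(C)c1O | intermediate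
7 | methyl 2-(acetyloxy)-4-methoxy-3,6-dimethylbenzoate | COC(=O)c1c(C)cc(OC)c(C)c1OC(C)=O | intermediate
8 | methyl 2-(acetyloxy)-3,6-bis(dibromomethyl)-4-methoxybenzoate | COC(=O)c1c(C(Br)Br)cc(OC)c(C(Br)Br)c1OC(C)=O | intermediate
9 | methyl 2-(acetyloxy)-3,6-diformyl-4-methoxybenzoate | COC(=O)c1c(C=O)cc(OC)c(C=O)c1OC(C)=O | intermediate (not isolated)
10 | 6-formyl-3,7-dihydroxy-5-methoxy-2-benzofuran-1(3H)-one (racemic) | O=Cc1c(OC)cc2C(O)OC(=O)c2c1O | intermediate
11 | 6-formyl-7-hydroxy-3,5-dimethoxy-2-benzofuran-1(3H)-one (racemic) | O=Cc1c(OC)cc2C(OC)OC(=O)c2c1O | intermediate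
12 | 6-formyl-3,5-dimethoxy-7-(methoxymethoxy)-2-benzofuran-1(3H)-one (racemic) | COCOc1c(C=O)c(OC)cc2C(OC)OC(=O)c12 | intermediate
13 | 6-(hydroxymethyl)-3,5-dimethoxy-7-(methoxymethoxy)-2-benzofuran-1(3H)-one (racemic) | COCOc1c(CO)c(OC)cc2C(OC)OC(=O)c12 | intermediate
14 | 4-methyloct-1-ene-1,3,5,7-tetrone (acylketene, racemic) | O=C=CC(=O)C(C)C(=O)CC(C)=O | intermediate (not isolated)
15 | [3,5-dimethoxy-7-(methoxymethoxy)-1-oxo-1,3-dihydro-2-benzofuran-6-yl]methyl 4-methyl-3,5,7-trioxooctanoate (stereoisomer and tautomer mixture) | CC(=O)CC(=O)C(C)C(=O)CC(=O)OCc1c(OC)cc2C(OC)OC(=O)c2c1OCOC | intermediate (not isolated)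
16 | [3,5-dimethoxy-7-(methoxymethoxy)-1-oxo-1,3-dihydro-2-benzofuran-6-yl]methyl 2-hydroxy-2,5-dimethyl-4,6-dioxocyclohexane-1-carboxylate (stereoisomer and tautomer mixture) | CC1C(=O)CC(C)(O)C(C(=O)OCc2c(OC)cc3C(OC)OC(=O)c3c2OCOC)C1=O | intermediate (not isolated)
17 | [3,5-dimethoxy-7-(methoxymethoxy)-1-oxo-1,3-dihydro-2-benzofuran-6-yl]methyl 2,4-dihydroxy-3,6-dimethylbenzoate (racemic) | COCOc1c(COC(=O)c3c(C)cc(O)c(C)c3O)c(OC)cc2C(OC)OC(=O)c12 | intermediate
18 | [3,5-dimethoxy-7-(methoxymethoxy)-1-oxo-1,3-dihydro-2-benzofuran-6-yl]methyl 2-hydroxy-4-methoxy-3,6-dimethylbenzoate (racemic) | COCOc1c(COC(=O)c3c(C)cc(OC)c(C)c3O)c(OC)cc2C(OC)OC(=O)c12 | intermediate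
19 | (3,7-dihydroxy-5-methoxy-1-oxo-1,3-dihydro-2-benzofuran-6-yl)methyl 2-hydroxy-4-methoxy-3,6-dimethylbenzoate (racemic) | COc1cc(C)c(C(=O)OCc2c(OC)cc3c(c2O)C(=O)OC3O)c(O)c1C | intermediate
20 | [(3R)-3-(acetyloxy)-7-hydroxy-5-methoxy-1-oxo-1,3-dihydro-2-benzofuran-6-yl]methyl 2-hydroxy-4-methoxy-3,6-dimethylbenzoate | COc1cc(C)c(C(=O)OCc2c(OC)cc3c(c2O)C(=O)O[C@H]3OC(C)=O)c(O)c1C | intermediate
21 | [(3R)-3,7-dihydroxy-5-methoxy-1-oxo-1,3-dihydro-2-benzofuran-6-yl]methyl 2-hydroxy-4-methoxy-3,6-dimethylbenzoate | COc1cc(C)c(C(=O)OCc2c(OC)cc3c(c2O)C(=O)O[C@H]3O)c(O)c1C | target

## Step count and risk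

Total step count: 15 (steps 1–3 for the dioxinone, steps 4–10 for the ring B alcohol, step 11 for the union, steps 12–15 for the end game). Longest linear sequence: 12 steps, from 5 to 21 (steps 4–15).

Least certain steps:

Step 11 (key step). The acylketene may be captured internally by the enolised diketone before the crowded benzylic alcohol reaches it. The triketo ester may also cyclise in the wrong mode or shed the alcohol by Claisen-type attack, and the base may open the pseudo-ester. Fallback: form the ester by carboxylate alkylation instead of ketene capture. It sets out from 6 and 13. 6 would be saponified (KOH, aqueous DMSO, 80 °C) to 2-hydroxy-4-methoxy-3,6-dimethylbenzoic acid F1. 13 would be converted with CBr4 and PPh3 in CH2Cl2 at 0 °C into 6-(bromomethyl)-3,5-dimethoxy-7-(methoxymethoxy)-2-benzofuran-1(3H)-one F2. The potassium carboxylate of F1 (KHCO3, DMF, rt) should displace the benzylic bromide of F2 by SN2, so the hindered carboxyl acts as a nucleophile and is never acylated. This comes back to the route at 18 and bypasses 17 and step 12.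

Step 6. Bromination may stall or overshoot unevenly at the two benzylic carbons, or turn to the ring position next to the methoxy group, because the ring is still fairly electron-rich. Fallback: oxidise the two methyl groups one after the other. It sets out from 7. NBS (2.1 equiv) should brominate the more electron-rich methyl between the two oxygens twice, giving methyl 2-(acetyloxy)-3-(dibromomethyl)-4-methoxy-6-methylbenzoate F3. AgNO3 in aqueous acetone would give methyl 2-(acetyloxy)-3-formyl-4-methoxy-6-methylbenzoate F4. The aldehyde would be parked as its acylal (Ac2O, cat. H2SO4), methyl 2-(acetyloxy)-3-[bis(acetyloxy)methyl]-4-methoxy-6-methylbenzoate F5, whose benzylic C–H is deactivated towards bromine radicals. A second NBS bromination (2.3 equiv) of the only remaining methyl would give methyl 2-(acetyloxy)-3-[bis(acetyloxy)methyl]-6-(dibromomethyl)-4-methoxybenzoate F6. The hydrolysis conditions of step 7 then return the route to 10.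

Step 13. Acid strong enough to hydrolyse the pseudo-ester may also ionise the benzylic ester or leave the acetal partly intact. Fallback: open the pseudo-ester at the acyl carbon with base while the phenol is still protected. It sets out from 18. LiOH (2.2 equiv, THF/H2O, 0 °C) should attack the lactone carbonyl and expel methanol; the hindered ring A ester, deactivated further as its phenoxide, should not react. Acidification with citric acid would give [3-hydroxy-5-methoxy-7-(methoxymethoxy)-1-oxo-1,3-dihydro-2-benzofuran-6-yl]methyl 2-hydroxy-4-methoxy-3,6-dimethylbenzoate F7. Its MOM ether alone then needs only brief, mild acid (CF3CO2H in CH2Cl2, 0 °C). This comes back at 19.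

Step 14. The enzyme may not accept the bulky substrate, racemisation of the slow enantiomer may lag behind acylation, or the enzyme may prefer the other enantiomer. Fallback: use small-molecule acyl-transfer catalysis in place of the enzyme. It sets out from 19. A chiral isothiourea catalyst of the benzotetramisole type (enantiomer chosen for the R product), isobutyric anhydride and i-Pr2NEt in CHCl3 at 0 °C would effect an acylative dynamic kinetic resolution; the amine also drives the ring-chain racemisation. The product would be [(3R)-7-hydroxy-5-methoxy-3-(2-methylpropanoyloxy)-1-oxo-1,3-dihydro-2-benzofuran-6-yl]methyl 2-hydroxy-4-methoxy-3,6-dimethylbenzoate F8. Lipase alcoholysis as in step 15 comes back at 21.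

Step 15. The freed lactol may lose configuration by ring opening while it remains in contact with the enzyme preparation, or the alcoholysis may be too slow at low temperature. Fallback: use an acyl group that is removed without enzyme, water or base. It sets out from 19. Step 14 would be run with vinyl chloroacetate to give [(3S)-3-[(chloroacetyl)oxy]-7-hydroxy-5-methoxy-1-oxo-1,3-dihydro-2-benzofuran-6-yl]methyl 2-hydroxy-4-methoxy-3,6-dimethylbenzoate F9. F9 has the same spatial arrangement as 20; the descriptor changes because the chloroacetoxy oxygen outranks the ring oxygen. Thiourea in THF/i-PrOH at 20 °C should then alkylate at sulfur and cyclise onto the ester carbonyl, releasing the lactol with its C3–O bond intact. This comes back at 21.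

## Further compounds

F1 | step 11 | 2-hydroxy-4-methoxy-3,6-dimethylbenzoic acid | OC(=O)c1c(C)cc(OC)c(C)c1O
F2 | step 11 | 6-(bromomethyl)-3,5-dimethoxy-7-(methoxymethoxy)-2-benzofuran-1(3H)-one (racemic) | COCOc1c(CBr)c(OC)cc2C(OC)OC(=O)c12
F3 | step 6 | methyl 2-(acetyloxy)-3-(dibromomethyl)-4-methoxy-6-methylbenzoate | COC(=O)c1c(C)cc(OC)c(C(Br)Br)c1OC(C)=O
F4 | step 6 | methyl 2-(acetyloxy)-3-formyl-4-methoxy-6-methylbenzoate | COC(=O)c1c(C)cc(OC)c(C=O)c1OC(C)=O
F5 | step 6 | methyl 2-(acetyloxy)-3-[bis(acetyloxy)methyl]-4-methoxy-6-methylbenzoate | COC(=O)c1c(C)cc(OC)c(C(OC(C)=O)OC(C)=O)c1OC(C)=O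
F6 | step 6 | methyl 2-(acetyloxy)-3-[bis(acetyloxy)methyl]-6-(dibromomethyl)-4-methoxybenzoate | COC(=O)c1c(C(Br)Br)cc(OC)c(C(OC(C)=O)OC(C)=O)c1OC(C)=O
F7 | step 13 | [3-hydroxy-5-methoxy-7-(methoxymethoxy)-1-oxo-1,3-dihydro-2-benzofuran-6-yl]methyl 2-hydroxy-4-methoxy-3,6-dimethylbenzoate (racemic) | COCOc1c(COC(=O)c3c(C)cc(OC)c(C)c3O)c(OC)cc2C(O)OC(=O)c12
F8 | step 14 | [(3R)-7-hydroxy-5-methoxy-3-(2-methylpropanoyloxy)-1-oxo-1,3-dihydro-2-benzofuran-6-yl]methyl 2-hydroxy-4-methoxy-3,6-dimethylbenzoate | COc1cc(C)c(C(=O)OCc2c(OC)cc3c(c2O)C(=O)O[C@H]3OC(=O)C(C)C)c(O)c1C
F9 | step 15 | [(3S)-3-[(chloroacetyl)oxy]-7-hydroxy-5-methoxy-1-oxo-1,3-dihydro-2-benzofuran-6-yl]methyl 2-hydroxy-4-methoxy-3,6-dimethylbenzoate | COc1cc(C)c(C(=O)OCc2c(OC)cc3c(c2O)C(=O)O[C@H]3OC(=O)CCl)c(O)c1C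
A1 | alternative 1 | tert-butyl{[2-(methoxy(trimethylsilyloxy)methylidene)-3-methoxybut-3-en-1-yl]oxy}dimethylsilane (1,3-dimethoxy-1-(trimethylsilyloxy)buta-1,3-diene carrying a tert-butyldimethylsilyloxymethyl group at C2) | C=C(OC)C(CO[Si](C)(C)C(C)(C)C)=C(OC)O[Si](C)(C)C
A2 | alternative 1 | methyl 4,4-diethoxybut-2-ynoate | CCOC(OCC)C#CC(=O)OC
A3 | alternative 1 | methyl 6-(diethoxymethyl)-2-hydroxy-4-methoxy-3-{[tert-butyl(dimethyl)silyl]oxymethyl}benzoate | CCOC(OCC)c1cc(OC)c(CO[Si](C)(C)C(C)(C)C)c(O)c1C(=O)OC
A4 | alternative 2 | 1-ethoxyprop-2-yn-1-yl 3-{dimethyl[(3-methoxyprop-2-yn-1-yl)oxy]silyl}prop-2-ynoate (racemic) | C#CC(OCC)OC(=O)C#C[Si](C)(C)OCC#COC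
A5 | alternative 2 | racemic tricycle: 3-ethoxy-5-methoxyphthalide whose C6–CH2–O–SiMe2–C7 bridge forms a fused 1,2-oxasilole ring | CCOC1OC(=O)c2c1cc(OC)c1CO[Si](C)(C)c21
A6 | alternative 2 | 3-ethoxy-7-hydroxy-6-(hydroxymethyl)-5-methoxy-2-benzofuran-1(3H)-one (racemic) | CCOC1OC(=O)c2c(O)c(CO)c(OC)cc12
A7 | alternative 3 | (S)-configured α-silyloxy benzocyclobutenone: the four-membered ketone analogue of A8, in which the carbonyl carbon is bonded directly to the CH(OSi) carbon | COc1cc2c(c(O[Si](C)(C)C(C)(C)C)c1COC(=O)c1c(C)cc(OC)c(C)c1O)C(=O)[C@H]2O[Si](C)(C)C(C)(C)C
A8 | alternative 3 | bis(tert-butyldimethylsilyl) ether of 21 at the C3 and C7 oxygens (3S by the priority rules, same spatial arrangement as 21) | COc1cc2c(c(O[Si](C)(C)C(C)(C)C)c1COC(=O)c1c(C)cc(OC)c(C)c1O)C(=O)O[C@H]2O[Si](C)(C)C(C)(C)C
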